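A direct plan would take docosanedioic acid A1, desymmetrise it statistically to the monomethyl ester 22-methoxy-22-oxodocosanoic acid A2, turn the acid end into the nitrile and the ester end into an aldehyde, add three carbons by allylation and hydroboration, oxidise to the 4-oxoaldehyde 22,25-dioxopentacosanenitrile A3, close the pyrrole with ammonia to the 2-alkylpyrrole 21-(1H-pyrrol-2-yl)henicosanenitrile A4 and formylate C5 last.
Its weakest steps would be:
- the differentiation of the two ends of the symmetric C22 diacid: a statistical half-hydrolysis followed by some eight redox and functional-group steps that add no skeletal complexity, including a carbinol stereocentre that would be made only to be oxidised away;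
- the double oxidation to A3 and its Paal–Knorr closure with ammonia: the γ-keto aldehyde would be prone to lactol or lactone formation and self-condensation, and the N-unsubstituted 2-alkylpyrrole A4 would be sensitive to acid and air;
- the Vilsmeier–Haack formylation as the last step: POCl3 and acid would act on the most precious and most oxidation-prone intermediate, with α/β mixtures and oligomerisation as possible losses.

**Plan of the new route**
The 2-formyl-1H-pyrrole of the target (numbered as pyrrole-2-carbaldehyde: N1, C2–C5, the exocyclic formyl carbon, free N–H, chain on C5) is a ring-contracted isomer of a 2-alkylpyridine N-oxide. Pyridine N1 and C2–C5 become the pyrrole ring, pyridine C6 becomes the CHO carbon and the N-oxide oxygen becomes the aldehyde oxygen.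
The retrosynthesis first cuts the pyrrole N1–C2 bond and rejoins nitrogen to the formyl carbon, giving pyridine N-oxide 10; it then cuts the chain at C10–C11 (cross-metathesis, then hydrogenation); last it cuts C20–C21 next to the ring (alkylation of 2-picolyllithium).
The pyridine ring is bought; the pyrrole ring arises from it only in the last step and brings its aldehyde with it.
So no symmetric diacid has to be differentiated, no 4-oxoaldehyde and no unsubstituted alkylpyrrole are handled, and there is no formylation step.

Key step: step 5

Assumption: 11-bromoundec-1-ene and undec-10-enenitrile are taken as purchasable, and the copper-assisted photolysis known for water-soluble pyridine N-oxides is assumed to tolerate aqueous methanol, which the lipophilic N-oxide 10 needs for solubility.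

Step 1
Reactants: 1 2-methylpyridine (2-picoline); 2 11-bromoundec-1-ene
Product: 4 2-(dodec-11-en-1-yl)pyridine, via 2-picolyllithium 3 (not isolated)
Conditions: 1 (1.2 equiv), n-BuLi (1.15 equiv), THF, −78 → −20 °C; then 2, −78 °C → rt
Reagents that add atoms: n-butyllithium, [Li]CCCC (lithium of intermediate 3 only)
Why: Lateral lithiation of 2-picoline gives the resonance-stabilised picolyl anion, whose SN2 alkylation by a primary bromide is a standard route to 2-alkylpyridines, and the terminal alkene is inert.

Step 2
Reactants: 4 2-(dodec-11-en-1-yl)pyridine; 5 undec-10-enenitrile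
Product: 8 21-(pyridin-2-yl)henicos-10-enenitrile (E/Z mixture), via alkenylpyridinium tosylate 6 (not isolated), via cyanoalkenylpyridinium tosylate 7 (not isolated)
Conditions: TsOH (anhydrous, 1.05 equiv), CH2Cl2, rt; then 5 (3 equiv), second-generation Hoveyda–Grubbs catalyst RuCl2(H2IMes)(=CH-C6H4-2-OiPr) (3 mol%), 40 °C, N2 sparge; then NaHCO3 (aq.)
Reagents that add atoms: 4-methylbenzenesulfonic acid, Cc1ccc(cc1)S(=O)(=O)O (counter-ion of intermediates 6 and 7 only)
Why: Olefin cross-metathesis of two unhindered terminal alkenes is driven by loss of ethene, the pyridine nitrogen is masked as its salt so that it cannot bind ruthenium, the cheap nitrile in excess should carry most of 4 into the cross product, and the E/Z ratio is irrelevant because the double bond is hydrogenated next.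

Step 3
Reactants: 8 21-(pyridin-2-yl)henicos-10-enenitrile
Product: 9 21-(pyridin-2-yl)henicosanenitrile
Conditions: H2 (1 atm), 10% Pd/C, EtOAc, rt
Reagents that add atoms: none
Why: Heterogeneous catalytic hydrogenation of a disubstituted alkene should be far faster than reduction of an aliphatic nitrile or a pyridine ring under neutral conditions at low pressure.

Step 4
Reactants: 9 21-(pyridin-2-yl)henicosanenitrile
Product: 10 2-(20-cyanoicosyl)pyridine 1-oxide
Conditions: mCPBA (1.2 equiv), CH2Cl2, 0 °C → rt; filtration through basic alumina
Reagents that add atoms: mCPBA, O=C(OO)c1cccc(Cl)c1 (N-oxide oxygen)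
Why: Peracid N-oxidation of a pyridine meets no competing site here, since the alkene is already saturated and the nitrile and the chain are inert to mCPBA.

Step 5
Reactants: 10 2-(20-cyanoicosyl)pyridine 1-oxide
Product: 13 21-(5-formyl-1H-pyrrol-2-yl)henicosanenitrile (target; 5-(20-cyanoicosyl)-1H-pyrrole-2-carbaldehyde), via 1,2-oxazepine 11 (not isolated), via 2H-pyrrole-2-carbaldehyde 12 (not isolated)
Conditions: hν (254 nm, low-pressure Hg lamp, quartz), CuSO4·5H2O (2 equiv), MeOH/H2O 9:1, 5 mM, N2, 15–20 °C, stopped at partial conversion
Reagents that add atoms: none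
Why: π→π* excitation of the N-oxide should shift oxygen from N1 to the unsubstituted α-carbon C6 through an oxaziridine-like geometry and open the ring to the 1,2-oxazepine 11; N–O cleavage and bonding of nitrogen to the former C5 then push C6 out of the ring as the formyl group (2H-pyrrole 12), and a proton shift from that sp3 carbon to nitrogen gives the aromatic 13. This is the photochemical ring contraction of pyridine N-oxides to 2-formylpyrroles, run in its copper-assisted form, in which the divalent copper of CuSO4 is thought to bind the ring-opened stage and favour recyclisation over hydration and polymerisation. The pyrrole ring closes by 1,5-bond formation within the cis,cis-azadienyl unit cut out of the pyridine ring (a five-membered electrocyclic-type closure whose geometry is fixed by the ring of origin). No stereocentre remains, because the only sp3 carbon, C2 of 12, is formed racemic and is erased on tautomerisation. The step needs regioselectivity between the two α-carbons: oxygen must walk to C6–H and not to the chain-bearing C2, which rests only on the steric shielding of C2 by the alkyl chain and on analogy with 2-methylpyridine N-oxide, so the opposite sense, ending in a 2-acylpyrrole of different polarity, is the expected minor channel. The saturated chain and the nitrile do not absorb at 254 nm, dilution should suppress intermolecular oxygen transfer, and the main expected loss, photodeoxygenation, only returns 9 for recycling through step 4.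

**Compound list**

1 | 2-methylpyridine (2-picoline) | Cc1ccccn1 | starting material
2 | 11-bromoundec-1-ene | C=CCCCCCCCCCBr | starting material
3 | (pyridin-2-ylmethyl)lithium (2-picolyllithium) | [Li]Cc1ccccn1 | intermediate
4 | 2-(dodec-11-en-1-yl)pyridine | C=CCCCCCCCCCCc1ccccn1 | intermediate
5 | undec-10-enenitrile | C=CCCCCCCCCC#N | starting material
6 | 2-(dodec-11-en-1-yl)pyridinium 4-methylbenzenesulfonate | C=CCCCCCCCCCCc1cccc[nH+]1.Cc1ccc(cc1)S(=O)(=O)[O-] | intermediate
7 | 2-(20-cyanoicos-11-en-1-yl)pyridinium 4-methylbenzenesulfonate (E/Z mixture) | N#CCCCCCCCCC=CCCCCCCCCCCc1cccc[nH+]1.Cc1ccc(cc1)S(=O)(=O)[O-] | intermediate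
8 | 21-(pyridin-2-yl)henicos-10-enenitrile (E/Z mixture) | N#CCCCCCCCCC=CCCCCCCCCCCc1ccccn1 | intermediate
9 | 21-(pyridin-2-yl)henicosanenitrile | N#CCCCCCCCCCCCCCCCCCCCCc1ccccn1 | intermediate
10 | 2-(20-cyanoicosyl)pyridine 1-oxide | N#CCCCCCCCCCCCCCCCCCCCCc1cccc[n+]1[O-] | intermediate
11 | 21-(1,2-oxazepin-3-yl)henicosanenitrile | N#CCCCCCCCCCCCCCCCCCCCCC1=NOC=CC=C1 | intermediate
12 | 5-(20-cyanoicosyl)-2H-pyrrole-2-carbaldehyde (racemic, transient) | N#CCCCCCCCCCCCCCCCCCCCCC1=NC(C=O)C=C1 | intermediate
13 | 21-(5-formyl-1H-pyrrol-2-yl)henicosanenitrile (5-(20-cyanoicosyl)-1H-pyrrole-2-carbaldehyde; no stereocentre) | N#CCCCCCCCCCCCCCCCCCCCCc1ccc(C=O)[nH]1 | target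

Total step count: 5. Longest linear sequence: 5 steps (from 1 and 2 to 13).

**Steps most likely to fail**

Step 5 (ring contraction). What may go wrong: oxygen migration to the chain-bearing α-carbon; photodeoxygenation back to the pyridine; secondary photolysis of the product; polymerisation of the ring-opened stage. The fallback sets out from compounds 2 and 5 and comes back to the route at compound 13; it joins the chain to a bought pyrrole dialdehyde by olefination. Cross-metathesis of 2 with an excess of 5 (RuCl2(H2IMes)(=CH-C6H4-2-OiPr), the second-generation Hoveyda–Grubbs catalyst, CH2Cl2, 40 °C) should give 20-bromoicos-10-enenitrile F1. PPh3 in refluxing MeCN should convert this bromide into (19-cyanononadec-10-en-1-yl)triphenylphosphonium bromide F2. The ylide of this salt (KN(SiMe3)2, THF, −78 °C) would be added to the sodium salt, made with NaH, of an excess of 1H-pyrrole-2,5-dicarbaldehyde F3, so that a mono-Wittig reaction gives 5-(20-cyanoicosa-1,11-dien-1-yl)-1H-pyrrole-2-carbaldehyde F4. Hydrogenation of this diene (H2, 10% Pd/C, EtOAc) should saturate both double bonds and leave the vinylogous-amide aldehyde, giving 13.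

Step 2 (cross-metathesis). What may go wrong: inhibition of the ruthenium carbene by incompletely protonated pyridine or by the nitrile; homodimerisation of either partner; double-bond migration before metathesis, which would give chain-length homologues that cannot be separated after hydrogenation. The fallback sets out from compounds 3 and 5 and comes back to the route at compound 9; it replaces the metathesis by an sp3–sp3 Suzuki–Miyaura coupling that fixes the chain length. 2-Picolyllithium 3 would be added to an excess of 1,9-dibromononane F5 to give 2-(10-bromodecyl)pyridine F6, which would be used promptly. Hydroboration of 5 with 9-BBN (THF, rt) should give 11-(9-borabicyclo[3.3.1]nonan-9-yl)undecanenitrile F7. Coupling of F6 with F7 (Pd(OAc)2, PCy3, K3PO4·H2O, THF, rt) should give 9 directly, so step 3 is bypassed as well.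

Step 1 (picolyl alkylation). What may go wrong: proton transfer from the product to the picolyl anion followed by a second alkylation; E2 elimination of the bromide. The fallback sets out from compound 2 and comes back to the route at compound 4; it uses a stabilised carbanion instead of the organolithium. Ethyl 2-(pyridin-2-yl)acetate F8 would be alkylated with 2 (NaH, DMF, 0 °C → rt) to ethyl 2-(pyridin-2-yl)tridec-12-enoate F9. Saponification (NaOH, EtOH/H2O) should give 2-(pyridin-2-yl)tridec-12-enoic acid F10, and acidification and warming to 50 °C should cause the ready decarboxylation of this 2-pyridylacetic acid and give 4.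

**Further compounds**

F1 | step 5 | 20-bromoicos-10-enenitrile (E/Z mixture) | N#CCCCCCCCCC=CCCCCCCCCCBr
F2 | step 5 | (19-cyanononadec-10-en-1-yl)triphenylphosphonium bromide (E/Z mixture) | N#CCCCCCCCCC=CCCCCCCCCC[P+](c1ccccc1)(c1ccccc1)c1ccccc1.[Br-]
F3 | step 5 | 1H-pyrrole-2,5-dicarbaldehyde (purchased) | O=Cc1ccc(C=O)[nH]1
F4 | step 5 | 5-(20-cyanoicosa-1,11-dien-1-yl)-1H-pyrrole-2-carbaldehyde (mixture of double-bond isomers) | N#CCCCCCCCCC=CCCCCCCCCC=Cc1ccc(C=O)[nH]1
F5 | step 2 | 1,9-dibromononane (purchased) | BrCCCCCCCCCBr
F6 | step 2 | 2-(10-bromodecyl)pyridine | BrCCCCCCCCCCc1ccccn1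
F7 | step 2 | 11-(9-borabicyclo[3.3.1]nonan-9-yl)undecanenitrile | N#CCCCCCCCCCCB1C2CCCC1CCC2
F8 | step 1 | ethyl 2-(pyridin-2-yl)acetate (purchased) | CCOC(=O)Cc1ccccn1
F9 | step 1 | ethyl 2-(pyridin-2-yl)tridec-12-enoate (racemic) | C=CCCCCCCCCCC(C(=O)OCC)c1ccccn1
F10 | step 1 | 2-(pyridin-2-yl)tridec-12-enoic acid (racemic) | C=CCCCCCCCCCC(C(=O)O)c1ccccn1
A1 | direct plan | docosanedioic acid | OC(=O)CCCCCCCCCCCCCCCCCCCCC(=O)O
A2 | direct plan | 22-methoxy-22-oxodocosanoic acid | COC(=O)CCCCCCCCCCCCCCCCCCCCC(=O)O
A3 | direct plan | 22,25-dioxopentacosanenitrile | N#CCCCCCCCCCCCCCCCCCCCCC(=O)CCC=O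
A4 | direct plan | 21-(1H-pyrrol-2-yl)henicosanenitrile | N#CCCCCCCCCCCCCCCCCCCCCc1ccc[nH]1
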